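A direct plan would close ring C last, by a chiral-acid-catalysed oxa-[4+2] cycloaddition of the ortho-quinone methide-type cation from salicylaldehyde A1 and trimethyl orthoformate A2 with vinylchroman A3, then convert 4-methoxyflavan A4 into the ketone and desilylate. Its weakest steps would be the cycloaddition, since no enantioselective version is known for such partners and the acid would meet prenyl alkenes and an ortho-prenylphenol; the twofold phenoxide ortho-C-prenylation to A5, since O- and mono-alkylation would compete; and the OMe-to-OH exchange plus oxidation at C4, which would add length without complexity.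

The new route rests on the C2–C1′ bond. Ring C is taken closed, as the γ-pyrone of 7-hydroxychromone, and its vinylogous ester (O1–C2=C3–C4=O) is used as the acceptor: ring B arrives at C2 as an arylboronic acid in a ligand-controlled, base-free palladium-catalysed 1,4-addition. This one operation joins the two halves and sets the only stereocentre with C4 already a ketone, so no cycloaddition has to be invented and no redox adjustment follows. Both prenyl groups come from regiodefined reactions, an aromatic Claisen rearrangement of a 1,1-dimethylallyl ether on ring A and an iodine–magnesium exchange/allylation on ring B, so no phenoxide C-alkylation is needed.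

Key step: step 8

Assumption: 7-hydroxychromone (4) is taken as a catalogue compound.
Remark: the sense of induction of the PyOx ligand in step 8 is assigned by analogy with cyclic enones, where the (S)-ligand leads to the (R)-series; if the analogy failed, the (S)-ligand would be used instead.

Step 1
Reactants: 1 2-methylbut-3-en-2-ol
Product: 3 methyl 2-methylbut-3-en-2-yl carbonate, via lithium 2-methylbut-3-en-2-olate 2 (not isolated)
Conditions: n-BuLi (1.05 equiv), THF, –78 → 0 °C; ClCO2Me (1.1 equiv), 0 °C → rt
Reagents that add atoms: methyl chloroformate, COC(=O)Cl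
Why: Carbonate formation by O-acylation of the lithium alkoxide of the tertiary allylic alcohol with the chloroformate; it gives the ionisable 1,1-dimethylallyl donor for step 2.

Step 2
Reactants: 4 7-hydroxychromen-4-one, 3 methyl 2-methylbut-3-en-2-yl carbonate
Product: 5 7-(2-methylbut-3-en-2-yloxy)chromen-4-one
Conditions: 3 (1.5 equiv), Pd(PPh3)4 (3 mol%), THF, 0 °C
Reagents that add atoms: none
Why: Tsuji–Trost O-allylation: zerovalent palladium ionises 3 with loss of CO2, the methoxide formed deprotonates the phenol, and the phenoxide should attack the π-(1,1-dimethylallyl)palladium cation at its more substituted terminus under kinetic control at 0 °C, giving the tertiary ether and not the prenyl ether.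

Step 3
Reactants: 5 7-(2-methylbut-3-en-2-yloxy)chromen-4-one
Product: 7 8-(3-methylbut-2-enyl)-4-oxochromen-7-yl acetate, via 7-hydroxy-8-(3-methylbut-2-enyl)chromen-4-one 6 (not isolated)
Conditions: Ac2O (5 equiv), PhNEt2, 150 °C
Reagents that add atoms: acetic anhydride, CC(=O)OC(C)=O
Why: Aromatic Claisen rearrangement: the [3,3] shift turns the 1,1-dimethylallyl ether into the linear prenyl group at C8, preferred over C6 because the C7–C8 bond has the higher π-bond order in the benzo-γ-pyrone (the usual outcome for 7-allyloxychromones and -coumarins), and in situ acetylation keeps phenol 6 from the abnormal Claisen pathway and from cyclising onto the prenyl group.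

Step 4
Reactants: 8 4-bromophenol, 9 isoprene
Product: 11 6-bromo-2,2-dimethylchroman, via 4-bromo-2-(3-methylbut-2-enyl)phenol 10 (not isolated)
Conditions: 9 (1.5 equiv), AgOSO2CF3 (5 mol%), ClCH2CH2Cl, rt
Reagents that add atoms: none
Why: Acid-catalysed chroman annulation of a phenol with a 1,3-diene: Friedel–Crafts ortho-prenylation by the isoprene-derived allyl cation (para is blocked by bromine) followed by Markovnikov hydroalkoxylation of the prenyl alkene by the phenol.

Step 5
Reactants: 11 6-bromo-2,2-dimethylchroman
Product: 12 6-bromo-8-iodo-2,2-dimethylchroman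
Conditions: NIS (1.1 equiv), CF3CO2H (0.3 equiv), MeCN, rt → 50 °C
Reagents that add atoms: N-iodosuccinimide, O=C1CCC(=O)N1I
Why: Electrophilic aromatic iodination: the ring oxygen directs ortho and para, the para position C6 carries bromine, so iodine should enter at C8, the only free position activated by oxygen.

Step 6
Reactants: 12 6-bromo-8-iodo-2,2-dimethylchroman, 13 prenyl bromide (1-bromo-3-methylbut-2-ene)
Product: 15 6-bromo-2,2-dimethyl-8-(3-methylbut-2-enyl)chroman, via (6-bromo-2,2-dimethylchroman-8-yl)magnesium chloride 14 (not isolated)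
Conditions: i-PrMgCl·LiCl (1.05 equiv), THF, –20 °C; CuI (10 mol%), 13 (1.3 equiv), –20 → 0 °C
Reagents that add atoms: none
Why: Iodine–magnesium exchange, much faster at the iodide ortho to oxygen than at the bromide, followed by copper-catalysed SN2 allylation of the arylmagnesium at the unhindered primary terminus of 13, which should give the linear prenyl group and leave the bromide for the next step.

Step 7
Reactants: 15 6-bromo-2,2-dimethyl-8-(3-methylbut-2-enyl)chroman
Product: 18 [2,2-dimethyl-8-(3-methylbut-2-enyl)chroman-6-yl]boronic acid, via 6-lithio-2,2-dimethyl-8-(3-methylbut-2-enyl)chroman 16 (not isolated), via lithium aryl(triisopropoxy)borate 17 (not isolated)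
Conditions: n-BuLi (1.1 equiv), THF, –78 °C; B(O-i-Pr)3 (1.5 equiv), –78 °C → rt; 1 M HCl, 0 °C
Reagents that add atoms: triisopropyl borate, CC(C)OB(OC(C)C)OC(C)C; water, O
Why: Bromine–lithium exchange and borylation of the aryllithium with the trialkyl borate, then hydrolysis of the ate complex to the boronic acid; the prenyl alkene and the chroman ether are inert to n-BuLi at –78 °C and brief cold dilute acid should not hydrate or cyclise the alkene.

Step 8
Reactants: 7 8-(3-methylbut-2-enyl)-4-oxochromen-7-yl acetate, 18 [2,2-dimethyl-8-(3-methylbut-2-enyl)chroman-6-yl]boronic acid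
Product: 19 (2S)-2-[2,2-dimethyl-8-(3-methylbut-2-enyl)chroman-6-yl]-8-(3-methylbut-2-enyl)-4-oxochroman-7-yl acetate
Conditions: 18 (2 equiv), Pd(OCOCF3)2 (5 mol%), (R)-t-BuPyOx [(R)-4-tert-butyl-2-(pyridin-2-yl)-4,5-dihydrooxazole] (6 mol%), NH4PF6 (30 mol%), H2O (5 equiv), ClCH2CH2Cl, 60 °C
Reagents that add atoms: none
Why: Transmetalation of 18 to the cationic divalent palladium–PyOx complex gives an arylpalladium species that inserts the C2=C3 bond of 7 with the aryl group going to C2, and the C3-bound palladium enolate is protonated by water to release 19 and a palladium hydroxide that takes up the next boronic acid, so the metal stays divalent throughout. The closest known reaction is the PyOx–palladium-catalysed asymmetric 1,4-addition of arylboronic acids to chromones, a base-free Hayashi–Miyaura-type conjugate addition. No ring is closed: ring C is already present in the γ-pyrone and only changes from sp2 to sp3 at C2. The C2 configuration is controlled by the ligand, whose tert-butyl group blocks one enantiotopic face of the bound enone in the insertion step, and the (R)-ligand is expected to give 2S. The step needs chemoselectivity for the electron-poor C2=C3 bond over the two trisubstituted prenyl alkenes, which are poor partners for carbopalladation, and it needs the enolate to be protonated faster than it expels O1, which the base-free aqueous medium should secure; the acetate keeps O7 from donating strongly into the enone and keeps the ortho-prenylphenol away from palladium.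

Step 9
Reactants: 19 (2S)-2-[2,2-dimethyl-8-(3-methylbut-2-enyl)chroman-6-yl]-8-(3-methylbut-2-enyl)-4-oxochroman-7-yl acetate
Product: 20 (2S)-2-[2,2-dimethyl-8-(3-methylbut-2-enyl)chroman-6-yl]-7-hydroxy-8-(3-methylbut-2-enyl)chroman-4-one (target)
Conditions: NH4OAc (10 equiv), MeOH/H2O (4:1), rt
Reagents that add atoms: none
Why: Ammonium acetate-mediated hydrolysis of the aryl acetate (ester solvolysis) at near-neutral pH: no phenoxide or C3 enolate builds up, so retro-oxa-Michael opening of ring C, the pathway that would racemise C2, should not occur, and the prenyl groups meet no strong acid.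

**Compound list**

1 | 2-methylbut-3-en-2-ol | C=CC(C)(C)O | starting material
2 | lithium 2-methylbut-3-en-2-olate | [Li]OC(C)(C)C=C | intermediate
3 | methyl 2-methylbut-3-en-2-yl carbonate | COC(=O)OC(C)(C)C=C | intermediate
4 | 7-hydroxychromen-4-one (7-hydroxychromone) | O=c1ccoc2cc(O)ccc12 | starting material
5 | 7-(2-methylbut-3-en-2-yloxy)chromen-4-one | C=CC(C)(C)Oc1ccc2c(c1)occc2=O | intermediate
6 | 7-hydroxy-8-(3-methylbut-2-enyl)chromen-4-one | CC(C)=CCc1c(O)ccc2c1occc2=O | intermediate
7 | 8-(3-methylbut-2-enyl)-4-oxochromen-7-yl acetate | CC(C)=CCc1c(OC(C)=O)ccc2c1occc2=O | intermediate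
8 | 4-bromophenol | Oc1ccc(Br)cc1 | starting material
9 | isoprene (2-methylbuta-1,3-diene) | C=CC(C)=C | starting material
10 | 4-bromo-2-(3-methylbut-2-enyl)phenol | CC(C)=CCc1cc(Br)ccc1O | intermediate
11 | 6-bromo-2,2-dimethylchroman | CC1(C)CCc2cc(Br)ccc2O1 | intermediate
12 | 6-bromo-8-iodo-2,2-dimethylchroman | CC1(C)CCc2cc(Br)cc(I)c2O1 | intermediate
13 | prenyl bromide (1-bromo-3-methylbut-2-ene) | CC(C)=CCBr | starting material
14 | (6-bromo-2,2-dimethylchroman-8-yl)magnesium chloride | CC1(C)CCc2cc(Br)cc([Mg]Cl)c2O1 | intermediate
15 | 6-bromo-2,2-dimethyl-8-(3-methylbut-2-enyl)chroman | CC(C)=CCc1cc(Br)cc2c1OC(C)(C)CC2 | intermediate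
16 | 6-lithio-2,2-dimethyl-8-(3-methylbut-2-enyl)chroman | [Li]c1cc(CC=C(C)C)c2OC(C)(C)CCc2c1 | intermediate
17 | lithium [2,2-dimethyl-8-(3-methylbut-2-enyl)chroman-6-yl]triisopropoxyborate | [Li+].CC(C)O[B-](OC(C)C)(OC(C)C)c1cc(CC=C(C)C)c2OC(C)(C)CCc2c1 | intermediate
18 | [2,2-dimethyl-8-(3-methylbut-2-enyl)chroman-6-yl]boronic acid | CC(C)=CCc1cc(B(O)O)cc2c1OC(C)(C)CC2 | intermediate
19 | (2S)-2-[2,2-dimethyl-8-(3-methylbut-2-enyl)chroman-6-yl]-8-(3-methylbut-2-enyl)-4-oxochroman-7-yl acetate | CC(C)=CCc1cc([C@@H]2CC(=O)c3ccc(OC(C)=O)c(CC=C(C)C)c3O2)cc2c1OC(C)(C)CC2 | intermediate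
20 | (2S)-2-[2,2-dimethyl-8-(3-methylbut-2-enyl)chroman-6-yl]-7-hydroxy-8-(3-methylbut-2-enyl)chroman-4-one | CC(C)=CCc1cc([C@@H]2CC(=O)c3ccc(O)c(CC=C(C)C)c3O2)cc2c1OC(C)(C)CC2 | target

Total step count: 9. Longest linear sequence: 6 (steps 4, 5, 6, 7, 8, 9).

Steps most likely to fail:

Step 8 (insufficient facial selectivity in the insertion, or slow turnover of the chiral catalyst on the electron-rich chromone while 18 is lost by protodeboronation). The fallback would set out from 7 and 18 and come back at 19. The same partners would be joined without asymmetric induction by the more reactive achiral catalyst Pd(OCOCF3)2/2,2′-bipyridine (AcOH/THF/H2O, 60 °C) to give the racemic flavanone acetate F1. The stereocentre would then be obtained by kinetic resolution through asymmetric transfer hydrogenation (RhCl(C5Me5)(TsDPEN), the catalyst antipode that reduces the 2R ketone faster, HCO2H/Et3N, EtOAc, 40 °C, to about half conversion). This should turn the 2R enantiomer into the cis-(2R,4R)-flavan-4-ol F2 and leave (2S)-19 for chromatographic separation.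

Step 3 (poor regioselectivity of the [3,3] shift between C8 and C6, or loss of the allyl unit as isoprene at the temperature needed). The fallback would set out from 4 and come back at 7 without any sigmatropic step. Iodination ortho to the phenol, between the two ring oxygens (NIS, DMF, 0 °C → rt), would give 7-hydroxy-8-iodochromen-4-one F3, and acetylation (Ac2O, pyridine) would give 8-iodo-4-oxochromen-7-yl acetate F4. Stille coupling with tributyl(3-methylbut-2-enyl)stannane (Pd(PPh3)4, DMF, 90 °C) should then deliver the linear prenyl group at C8 to give 7.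

Step 9 (partial racemisation through reversible opening of ring C, or incomplete solvolysis of the hindered acetate). The fallback would set out from 7 and come back at 20, with a fluoride-labile group in place of the acetate. Deacetylation at the achiral chromone stage (NH4OAc, aq. MeOH) would give 6, and silylation (TBSCl, imidazole, DMF) would give 7-(tert-butyldimethylsilyloxy)-8-(3-methylbut-2-enyl)chromen-4-one F5. The 1,4-addition of 18 under the conditions of step 8 would give the (2S)-7-(tert-butyldimethylsilyloxy)flavanone F6, and HF·pyridine (THF, 0 °C) should then release 20 under acidic, non-epimerising conditions.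

**Further compounds**

F1 | step 8 | racemic 2-[2,2-dimethyl-8-(3-methylbut-2-enyl)chroman-6-yl]-8-(3-methylbut-2-enyl)-4-oxochroman-7-yl acetate | CC(C)=CCc1cc(C2CC(=O)c3ccc(OC(C)=O)c(CC=C(C)C)c3O2)cc2c1OC(C)(C)CC2
F2 | step 8 | (2R,4R)-2-[2,2-dimethyl-8-(3-methylbut-2-enyl)chroman-6-yl]-4-hydroxy-8-(3-methylbut-2-enyl)chroman-7-yl acetate | CC(C)=CCc1cc([C@H]2C[C@@H](O)c3ccc(OC(C)=O)c(CC=C(C)C)c3O2)cc2c1OC(C)(C)CC2
F3 | step 3 | 7-hydroxy-8-iodochromen-4-one | O=c1ccoc2c(I)c(O)ccc12
F4 | step 3 | 8-iodo-4-oxochromen-7-yl acetate | CC(=O)Oc1ccc2c(c1I)occc2=O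
F5 | step 9 | 7-(tert-butyldimethylsilyloxy)-8-(3-methylbut-2-enyl)chromen-4-one | CC(C)=CCc1c(O[Si](C)(C)C(C)(C)C)ccc2c1occc2=O
F6 | step 9 | (2S)-7-(tert-butyldimethylsilyloxy)-2-[2,2-dimethyl-8-(3-methylbut-2-enyl)chroman-6-yl]-8-(3-methylbut-2-enyl)chroman-4-one | CC(C)=CCc1cc([C@@H]2CC(=O)c3ccc(O[Si](C)(C)C(C)(C)C)c(CC=C(C)C)c3O2)cc2c1OC(C)(C)CC2
A1 | direct plan | 2-hydroxy-3-(3-methylbut-2-enyl)-4-(triisopropylsilyloxy)benzaldehyde | CC(C)=CCc1c(O)c(C=O)ccc1O[Si](C(C)C)(C(C)C)C(C)C
A2 | direct plan | trimethyl orthoformate | COC(OC)OC
A3 | direct plan | 2,2-dimethyl-8-(3-methylbut-2-enyl)-6-vinylchroman | C=Cc1cc(CC=C(C)C)c2OC(C)(C)CCc2c1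
A4 | direct plan | (2S)-2-[2,2-dimethyl-8-(3-methylbut-2-enyl)chroman-6-yl]-4-methoxy-8-(3-methylbut-2-enyl)-7-(triisopropylsilyloxy)chroman (both C4 epimers) | COC1C[C@@H](c2cc(CC=C(C)C)c3OC(C)(C)CCc3c2)Oc2c(CC=C(C)C)c(O[Si](C(C)C)(C(C)C)C(C)C)ccc12
A5 | direct plan | 4-bromo-2,6-bis(3-methylbut-2-enyl)phenol | CC(C)=CCc1cc(Br)cc(CC=C(C)C)c1O
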